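The target of a flask comes from a race for the substrate: the catalysed step makes target, and the uncatalysed step makes side product.

- ochre: substrate 1.6 M; free catalyst 80 mM; run made earlier
- flask: substrate 0.80 M; free catalyst 80 mM; time 40 h

ochre run (percent of the substrate charged)

| time / h | substrate / % | target / % | side product / % |
|---|---|---|---|
| 0.500 | 81 | 8 | 11 |
| 1.33 | 58 | 21 | 23 |
| 2.50 | 33 | 27 | 38 |
| 4.00 | 18 | 36 | 47 |

(each reading ± 1.5 percentage points)

- steps thought possible: substrate + free catalyst -> spent catalyst; substrate + free catalyst -> free catalyst + target; substrate -> side product
- the reaction counts as stopped when no species that holds the substrate changes by six tenths of a point or more over the second half of the time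

1. the state of affairs at 40 h: stopped, and by what, or still going (no working catalyst is left / it is still moving / all of the substrate has reacted)
2. part of the substrate gone at 40 h
3. the target standing at 40 h, as a percentage of the substrate charged
4. the side product standing at 40 h, as a percentage of the substrate charged
5. amount of target if the flask were left three thousand times as long, in percent of the substrate charged

Both steps are first order in substrate, and the catalysed one also scales with free catalyst, which makes it pseudo-first-order while free catalyst holds. The substrate charge therefore cancels from the ratio of the products. The last ochre reading gives free catalyst times side product over target, 104 mM. This is the free catalyst at which both products grow at equal pace, the break-even catalyst.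

A second way uses other readings, those at 2.50 h, and gives 113 mM. Dying catalyst would make this number rise with time, but the later value is lower. A scatter of 1.5 percentage points on a target of 27% makes the gap of 8.15 mM no cause for alarm. The later reading has the larger amounts, so it is the one carried.

The last ochre reading puts the fall of substrate at 0.429 h⁻¹, a half-life of 1.62 h. The flask holds the same free catalyst, so the same half-life applies. That is 24.7 half-lives in 40 h, and the estimate for the flask leaves <0.001% of the substrate. My reckoning for the flask gives target as free catalyst over free catalyst plus break-even catalyst, 43.4%, and side product as the remaining 56.6%. With that estimate of <0.001% of the substrate left, my reckoning puts the long-run target at the same 43.4%.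

The forecast says all of the substrate has reacted, with 100% gone, 43.5% target, 55.5% side product and 43.5% in the long run, because “Nothing remains to react”.

The flask gives this: all of the substrate has reacted, >99.9% gone, 43.1% target, 56.3% side product, 43.1% in the long run.

    substrate + free catalyst → spent catalyst (k = 8.70 × 10⁻⁶ L mol⁻¹ s⁻¹)
    substrate + free catalyst → free catalyst + target (k = 6.50 × 10⁻⁴ L mol⁻¹ s⁻¹)
    substrate → side product (k = 6.60 × 10⁻⁵ s⁻¹)

In the flask both routes ran side by side while substrate stood, and 3.49% of it remained at 8.00 h. Free catalyst stood at 94.2% of its charge at 40.0 h, with 5.77% as spent catalyst. The flask's charge of 80 mM lay below the break-even 104 mM, and the flask held more side product than target. The neighbour flask with 0.20 M of free catalyst lies above break-even. There the same formula gives 65.8%, and that flask held 65.4% target.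

The numbers in the tables stem from a simulated flask for substances that don't exist; the scatter is artificial.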